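# Proposed total synthesis of CNP0180877.1 ((2S,3R,4S,5S,9R,10S,13R)-2-acetoxy-3-hydroxy-19-oxolabd-7-en-15-oic acid)

## Structural features

The target is a bicyclic diterpenoid acid of the ent-labdane type: a trans-fused decalin (ring A = C1–C5, C10; ring B = C5–C10) with a trisubstituted C7=C8 alkene, the C17 methyl group on C8 and, on C9, the saturated chain C11–C12–C13(C16)–C14–C15O2H. Six stereocentres are contiguous around the rings: C2 (equatorial acetoxy), C3 (axial hydroxy), quaternary C4 (equatorial C18 methyl, axial C19 formyl), C5, quaternary C10 (axial C20 methyl) and C9; the seventh, C13, sits alone in the chain. C19, C20 and C11 lie on one face, and H5, H9, C18 and both ring oxygens on the other, so the 2,3-diol is cis and O3 is trans to C19 across the C3–C4 bond. The fragile groups are the β-hydroxy aldehyde C3(OH)–C4–C19HO (retro-aldol in base), the monoacetate of a cis-diol (acyl migration), the 7-ene (acid moves it to the tetrasubstituted 8-position) and the free acid. The real difficulty is the congested C4–C5–C10 array, with two quaternary carbons at the ring fusion and a 1,3-diaxial C19/C20 pair, together with telling O2 from O3 and placing the alkene at C7=C8. The key step exploits the fact that C5, C10 and C9 are neighbours on ring B: C9=C10 serves as an (E)-3-methyl-2-enal, C5=C6–C7=C8 as a diene, and the ring A atoms C1–C4 as the tether between C10 and C5, so one cycloaddition closes both rings.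

## Logic of the disconnections

**38 to 36.** The acetyl–O2 bond is cut. An acetate on a cis-diol would not survive the basic and hydridic steps before it, so it is put on last. This leaves 36, in which both hydroxyl groups can be carried as one ketal. The forward step must acylate the equatorial O2 and leave the axial, neopentyl O3 alone; the C15 acid is acylated transiently (37) and freed again on work-up.

**36 to 32.** The ketal C–O bonds, the C19 oxidation level, the O19–Si bond and the ester O–CH3 bond are cut in turn (36, 35, 34, 33, 32). The β-hydroxy aldehyde and the acid are thus exposed only at the end, and 32 is fully protected and robust. The forward order is fixed by this: saponification before any aldehyde exists, oxidation of C19 while the diol is still masked, and a ketal hydrolysis mild enough to leave the 7-ene in place.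

**32 to 29.** The C7–H bond is traced back to a C7–O bond (31), then to the C7 ketone (30) and its silyl enol ether (29). Oxygen at C7 is what the cycloaddition leaves behind, and passing through C7=C8 removes the extra C8 stereocentre. The forward step must enolise the ketone towards C8, not towards C6.

**29 to 23 + 26.** The C11–C12 bond is cut, as a C11=C12 alkene in 28. This joins a bicyclic aldehyde to a five-carbon unit that brings C13 from the chiral pool. The forward olefination has to work on a hindered aldehyde without touching C9, and the hydrogenation has to spare the enol ether.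

**23 to 22.** The bonds C5–C10 and C8–C9 are cut together. This removes both rings and four stereocentres and leaves an acyclic trienal whose only stereocentres are C2, C3 and C4. The forward step must be endo-selective and must choose one diene face. The configuration of 22 (2S,3R,4R in labdane numbering, (E)-enal, (Z)-enol ether) maps onto 23 and 38 as it stands; the only change made to the pair is a tert-butyldiphenylsilyl group on O19, which the supply route requires.

**22 to 19.** The formyl group is traced back to a methyl ester (21, 20) and the silyloxy diene to an enone (19). A free enal with γ-hydrogens would itself be enolised by the silyl triflate and amine, and would react in the olefination before that, so it is unveiled last. The reduction and oxidation must spare the silyl dienol ether.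

**19 to 15 + 16.** The C5=C6 bond is cut (17), and the ketal is traced back to two silyl ethers (18). This gives a non-enolisable neopentyl aldehyde and a four-carbon phosphonate that carries C6, C7, C8 and C17. The forward olefination must be (E)-selective on a hindered aldehyde.

**15 to 9.** C19 is traced back to a vinyl group (14, 13, 12, 11, 10) and C5 to a hydroxymethyl group. The reason is stereochemical. The iridium-catalysed tert-(hydroxy)prenylation puts the carbinol oxygen anti to the hydroxymethyl group. If the hydroxymethyl group were used as C19 and the vinyl group as C5, this would give the C4 epimer of 22. With the roles exchanged, the same adduct has O3 syn to C19 and anti to C18, as required. The forward sequence must cleave the vinyl group in the presence of the enoate and must keep the two CH2O arms on C4 distinct at all times.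

**9 to 6 + 7.** The C3–C4 bond is cut. This sets the quaternary C4 and the C3 carbinol in one catalytic step from a primary alcohol and a racemic vinyl epoxide. The catalyst has to override the bias of the C2 stereocentre and give the 2,3-anti adduct.

**6 to 1.** The bonds C9–C11 and C10–C20 are cut (5, 4, 3), then C1–C10 (2, 1). Methylalumination of a terminal alkyne followed by acylation fixes the (E)-trisubstituted alkene without an isomer problem, and the alkyne comes from an acetylide and a glycidyl ether that supplies C2. The forward steps need a terminal alkyne and an ether-protected O2.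

**26 to 24.** The C12–P bond and the C12–Br bond are cut (25), back to the lactone, whose C–O bond becomes C12–Br. The C13 stereocentre is never involved.

## Other disconnections considered

**Alternative 1:** The cut is C2–C3. In the forward step SmI2 would couple the C2 aldehyde of trialdehyde A2 with one of the two formyl groups on C4, to give the cis-2,3-diol 19-aldehyde allyl ester A1.
- In its favour: C19 is at the aldehyde level from the start, so no protecting group or late oxidation is needed there; on this point the alternative is better than the chosen plan. The chelated ketyl coupling should give the cis-diol directly.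
- Against it: one step has to choose between two diastereotopic formyl groups (which sets C4) and between the faces of the C2 aldehyde, under substrate control only. A2 carries an enolisable aldehyde next to a 1,3-dialdehyde, and the product is a samarium alkoxide of a β-hydroxy aldehyde, open to retro-aldol and over-reduction.
- Comparison: it forms one bond and one ring, against two bonds, two rings and four stereocentres in the chosen plan, and ring B with C5, C9 and C10 must be built separately. The mechanism is radical and chelation-controlled, less predictable than a pericyclic step with endo and (E)-geometry control. A1 needs the same selective O2 acetylation as 36, so on that point the two are equal.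

**Alternative 2:** The cuts are C5–C6 and C1–C10. In the forward step Ph3PAuNTf2 would activate the allene of A4; C5 of the C5=C10 alkene attacks C6, and the C10 cation is trapped by C1 of the silyl enol ether, to give the 2-oxo-7-ene decalin A3.
- In its favour: it forms two rings and two bonds in one step, equal to the chosen plan. The 7-ene arrives in place after protodeauration, which is better than the three steps the chosen plan spends on it. O2 appears as a ketone, already distinct from O3, which is also better for the final acetylation.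
- Against it: the silyl enol ether is a better nucleophile for the gold-bound allene than the trisubstituted alkene, so a direct closure onto the allene competes. The cascade needs a chair–chair fold with a quaternary carbon next to the nucleophilic alkene. A4 must be assembled as an acyclic chain with four stereocentres (C3, C4, C9, C13) and a defined (E)-alkene, and the allyl ester has to pass through a cationic step. The C2 ketone must later be reduced with the correct facial selectivity.
- Comparison: fewer steps after the cyclisation, but a longer and harder precursor, and stereocontrol that rests on conformational preference in a cation–olefin cascade.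

**Alternative 3:** The cut is C9–C10. In the forward step Fe(acac)3 and PhSiH3 would transfer a hydrogen atom to C1 of cyclohexene A6, and the tertiary C10 radical would add 6-exo to C9 of the (2E,4Z)-dienoate, to give the trans-decalin ester A5.
- In its favour: the conditions are mild and tolerate the ketal and silyl ether, the same protecting pattern as in the chosen plan, so the end game is equal. The 7-ene is carried in as the (4Z)-alkene, which is better than the chosen plan on this point. A radical addition is little affected by the congestion at C10.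
- Against it: only one ring and one C–C bond are formed, and ring A with C2, C3, C4 and C5 must be prepared beforehand. The ring fusion depends on the face by which a planar radical is attacked, and C9 depends on the conformation of the dienoate. The (4Z)-alkene is prone to isomerisation. A5 ends at C12, so the chain still needs three more carbons and the C13 stereocentre.
- Comparison: it builds less of the skeleton per step than the cycloaddition and needs more steps on both sides of the key step.

Key step: step 15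

Assumption: the iridium-catalysed tert-(hydroxy)prenylation is taken to be anti-selective (carbinol oxygen anti to the hydroxymethyl group) with the aldehyde face fixed by the ligand, so the Tol-BINAP antipode in step 5 is specified by the face it must attack.

Locants C1–C20 follow labdane numbering. TBS = tert-butyldimethylsilyl, TES = triethylsilyl, TBDPS = tert-butyldiphenylsilyl, PMB = 4-methoxybenzyl.

## Route

**Step 1**
Reactants: 1 (S)-2-[(PMB-oxy)methyl]oxirane
Product: 2 (S)-1-(PMB-oxy)pent-4-yn-2-ol
Conditions: LiC≡CH·H2NCH2CH2NH2 (1.5 equiv), DMSO, 0 °C → rt; aq. NH4Cl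
Reagents that add atoms: lithium acetylide–ethylenediamine complex, [Li+].[C-]#C.NCCN
Why: SN2 opening of a terminal epoxide by an acetylide at the unsubstituted carbon (C1) forms C1–C10; the C2 stereocentre is not touched, so (S)-1 should give (S)-2.

**Step 2**
Reactants: 2 (S)-1-(PMB-oxy)pent-4-yn-2-ol
Product: 3 (S)-2-(TBS-oxy)-1-(PMB-oxy)pent-4-yne
Conditions: TBSCl (1.3 equiv), imidazole (2.5 equiv), DMF, rt
Reagents that add atoms: tert-butyldimethylsilyl chloride, CC(C)(C)[Si](C)(C)Cl
Why: Standard silylation of a secondary alcohol; an ether at O2 is needed because the next step uses a Lewis-acidic alane and an acylating agent.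

**Step 3**
Reactants: 3 (S)-2-(TBS-oxy)-1-(PMB-oxy)pent-4-yne
Product: 5 methyl (2E,5S)-3-methyl-6-(PMB-oxy)-5-(TBS-oxy)hex-2-enoate, via alkenylalane 4 (not isolated)
Conditions: Me3Al (2.5 equiv), Cp2ZrCl2 (0.25 equiv), CH2Cl2, 0 °C → rt; then ClCO2Me (3 equiv), 0 °C → rt; aq. HCl
Reagents that add atoms: trimethylaluminium, C[Al](C)C; methyl chloroformate, COC(=O)Cl
Why: Zirconium-catalysed methylalumination is a syn carbometalation that puts the methyl group on C10 and aluminium on C9; acylation of the alkenylalane by the chloroformate goes with retention, so C1 ends trans to C11 and the (E)-enoate should form as a single isomer.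

**Step 4**
Reactants: 5 methyl (2E,5S)-3-methyl-6-(PMB-oxy)-5-(TBS-oxy)hex-2-enoate
Product: 6 methyl (2E,5S)-6-hydroxy-3-methyl-5-(TBS-oxy)hex-2-enoate
Conditions: DDQ (1.3 equiv), CH2Cl2–pH 7 buffer (10:1), 0 °C → rt
Reagents that add atoms: none
Why: Oxidative cleavage of a PMB ether (benzylic hydride abstraction, then hydrolysis of the oxocarbenium ion); there is no free neighbouring hydroxyl to trap the cation as an acetal, and the silyl ether and enoate are inert.

**Step 5**
Reactants: 6 methyl (2E,5S)-6-hydroxy-3-methyl-5-(TBS-oxy)hex-2-enoate; 7 2-methyl-2-vinyloxirane (racemic)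
Product: 9 methyl (2E,5S,6R,7S)-6-hydroxy-7-(hydroxymethyl)-3,7-dimethyl-5-(TBS-oxy)nona-2,8-dienoate, via aldehyde 8 (not isolated)
Conditions: preformed π-allyliridium C,O-benzoate from [Ir(cod)Cl]2, Tol-BINAP (antipode that adds to the Re face of 8), 4-cyano-3-nitrobenzoic acid and allyl acetate (5 mol %), K3PO4 (5 mol %), 7 (3 equiv), THF, 60 °C
Reagents that add atoms: none
Why: Iridium-catalysed transfer-hydrogenative tert-(hydroxy)prenylation of a primary alcohol: the catalyst dehydrogenates 6 to 8, the vinyl epoxide ionises to an allyliridium alkoxide, and the (E)-σ-allyl adds through a closed chair-like transition state. The chair places the carbinol oxygen anti to the hydroxymethyl group and so fixes C4 relative to C3, while the ligand fixes the aldehyde face and gives the 2,3-anti carbinol (3R in labdane numbering).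

**Step 6**
Reactants: 9 methyl (2E,5S,6R,7S)-6-hydroxy-7-(hydroxymethyl)-3,7-dimethyl-5-(TBS-oxy)nona-2,8-dienoate
Product: 10 methyl (2E,5S,6R,7S)-3,7-dimethyl-5-(TBS-oxy)-6-(TES-oxy)-7-[(TES-oxy)methyl]nona-2,8-dienoate
Conditions: TESOTf (2.5 equiv), 2,6-lutidine (4 equiv), CH2Cl2, −78 → 0 °C
Reagents that add atoms: triethylsilyl triflate, CC[Si](CC)(CC)OS(=O)(=O)C(F)(F)F
Why: Silyl triflate silylation of both hydroxyl groups, including the hindered C3 carbinol; the primary triethylsilyl ether is the temporary mask of the future C5 and can later be oxidised directly.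

**Step 7**
Reactants: 10 methyl (2E,5S,6R,7S)-3,7-dimethyl-5-(TBS-oxy)-6-(TES-oxy)-7-[(TES-oxy)methyl]nona-2,8-dienoate
Product: 13 methyl (2E,5S,6R,7S)-7-(hydroxymethyl)-3,7-dimethyl-5-(TBS-oxy)-6,8-bis(TES-oxy)oct-2-enoate, via vicinal diol 11 (not isolated), via aldehyde 12 (not isolated)
Conditions: OsO4 (2 mol %), NaIO4 (4 equiv), 2,6-lutidine (2 equiv), dioxane–H2O (3:1), rt; extractive work-up; then NaBH4, CeCl3·7H2O, MeOH, −40 °C
Reagents that add atoms: osmium tetroxide, O=[Os](=O)(=O)=O; sodium periodate, [Na+].[O-]I(=O)(=O)=O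
Why: Lemieux–Johnson cleavage should take the monosubstituted vinyl group and leave the electron-poor trisubstituted enoate; the vinyl carbon becomes C19. The cold, buffered borohydride reduction is chosen to avoid 1,3-silyl migration between the two CH2O arms, which would scramble C4.

**Step 8**
Reactants: 13 methyl (2E,5S,6R,7S)-7-(hydroxymethyl)-3,7-dimethyl-5-(TBS-oxy)-6,8-bis(TES-oxy)oct-2-enoate
Product: 14 methyl (2E,5S,6R,7R)-3,7-dimethyl-5-(TBS-oxy)-7-[(TBDPS-oxy)methyl]-6,8-bis(TES-oxy)oct-2-enoate
Conditions: TBDPSCl (1.3 equiv), imidazole (2.5 equiv), DMAP (cat.), DMF, rt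
Reagents that add atoms: tert-butyl(chloro)diphenylsilane, CC(C)(C)[Si](Cl)(c1ccccc1)c1ccccc1
Why: Silylation of the neopentyl primary alcohol; the TBDPS ether at O19 is chosen because it survives the acidic fluoride treatment of step 11 that removes the other silyl ethers.

**Step 9**
Reactants: 14 methyl (2E,5S,6R,7R)-3,7-dimethyl-5-(TBS-oxy)-7-[(TBDPS-oxy)methyl]-6,8-bis(TES-oxy)oct-2-enoate
Product: 15 methyl (2E,5S,6R,7R)-3,7-dimethyl-8-oxo-5-(TBS-oxy)-7-[(TBDPS-oxy)methyl]-6-(TES-oxy)oct-2-enoate
Conditions: (COCl)2 (4 equiv), DMSO (8 equiv), CH2Cl2, −78 → −30 °C; then Et3N (12 equiv), −78 °C → rt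
Reagents that add atoms: none
Why: Swern oxidation of a primary triethylsilyl ether: the chlorosulfonium reagent exchanges at the least hindered primary silyl ether and gives the aldehyde directly, while secondary triethylsilyl, TBS and TBDPS ethers are not attacked. The aldehyde (C5) has no α-hydrogen and cannot epimerise.

**Step 10**
Reactants: 15 methyl (2E,5S,6R,7R)-3,7-dimethyl-8-oxo-5-(TBS-oxy)-7-[(TBDPS-oxy)methyl]-6-(TES-oxy)oct-2-enoate; 16 dimethyl (2-oxobutyl)phosphonate
Product: 17 methyl (2E,5S,6R,7R,8E)-3,7-dimethyl-10-oxo-5-(TBS-oxy)-7-[(TBDPS-oxy)methyl]-6-(TES-oxy)dodeca-2,8-dienoate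
Conditions: 16 (1.5 equiv), Ba(OH)2 (activated, 1.2 equiv), THF–H2O (40:1), rt
Reagents that add atoms: none
Why: Horner–Wadsworth–Emmons olefination with a β-ketophosphonate forms C5=C6 as the (E)-enone; mild barium hydroxide conditions suit a hindered, non-enolisable aldehyde and leave the unreactive β,β-disubstituted enoate alone.

**Step 11**
Reactants: 17 methyl (2E,5S,6R,7R,8E)-3,7-dimethyl-10-oxo-5-(TBS-oxy)-7-[(TBDPS-oxy)methyl]-6-(TES-oxy)dodeca-2,8-dienoate
Product: 19 methyl (2E,5S,6R,7R,8E)-5,6-(isopropylidenedioxy)-3,7-dimethyl-10-oxo-7-[(TBDPS-oxy)methyl]dodeca-2,8-dienoate, via diol 18 (not isolated)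
Conditions: HF·pyridine, pyridine, THF, 0 °C → rt; work-up; then Me2C(OMe)2 (5 equiv), PPTS (cat.), CH2Cl2, rt
Reagents that add atoms: 2,2-dimethoxypropane, COC(C)(C)OC
Why: Acidic fluoride removes the two secondary silyl ethers faster than the neopentyl TBDPS ether, and acid-catalysed transketalisation then closes the only possible acetonide. The anti-diol gives the cis-dioxolane; the crude diol is ketalised at once so that O2 has little time for conjugate addition to the enone.

**Step 12**
Reactants: 19 methyl (2E,5S,6R,7R,8E)-5,6-(isopropylidenedioxy)-3,7-dimethyl-10-oxo-7-[(TBDPS-oxy)methyl]dodeca-2,8-dienoate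
Product: 20 methyl (2E,5S,6R,7R,8E,10Z)-5,6-(isopropylidenedioxy)-3,7-dimethyl-10-(TBS-oxy)-7-[(TBDPS-oxy)methyl]dodeca-2,8,10-trienoate
Conditions: TBSOTf (1.3 equiv), Et3N (2.5 equiv), CH2Cl2, −78 → 0 °C
Reagents that add atoms: tert-butyldimethylsilyl triflate, CC(C)(C)[Si](C)(C)OS(=O)(=O)C(F)(F)F
Why: Soft enolisation and O-silylation of the ethyl ketone; C8 is the only enolisable position because C4 is quaternary, and the (Z)-enol ether (C17 trans to C6) is the usual product. The enoate is not enolised under these conditions, which is why C11 is still an ester here.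

**Step 13**
Reactants: 20 methyl (2E,5S,6R,7R,8E,10Z)-5,6-(isopropylidenedioxy)-3,7-dimethyl-10-(TBS-oxy)-7-[(TBDPS-oxy)methyl]dodeca-2,8,10-trienoate
Product: 21 (2E,5S,6R,7R,8E,10Z)-5,6-(isopropylidenedioxy)-3,7-dimethyl-10-(TBS-oxy)-7-[(TBDPS-oxy)methyl]dodeca-2,8,10-trien-1-ol
Conditions: i-Bu2AlH (2.3 equiv), CH2Cl2, −78 °C; aq. KNaC4H4O6
Reagents that add atoms: none
Why: 1,2-Reduction of an α,β-unsaturated ester to the allylic alcohol; silyl enol ether, silyl ether and acetonide are stable to the hydride at −78 °C.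

**Step 14**
Reactants: 21 (2E,5S,6R,7R,8E,10Z)-5,6-(isopropylidenedioxy)-3,7-dimethyl-10-(TBS-oxy)-7-[(TBDPS-oxy)methyl]dodeca-2,8,10-trien-1-ol
Product: 22 (2E,5S,6R,7R,8E,10Z)-5,6-(isopropylidenedioxy)-3,7-dimethyl-10-(TBS-oxy)-7-[(TBDPS-oxy)methyl]dodeca-2,8,10-trienal
Conditions: MnO2 (20 equiv), CH2Cl2, rt
Reagents that add atoms: none
Why: Allylic oxidation with MnO2 is neutral and heterogeneous, so the acid-sensitive silyl dienol ether should survive and the (E)-geometry of the enal should be kept.

**Step 15**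
Reactants: 22 (2E,5S,6R,7R,8E,10Z)-5,6-(isopropylidenedioxy)-3,7-dimethyl-10-(TBS-oxy)-7-[(TBDPS-oxy)methyl]dodeca-2,8,10-trienal
Product: 23 (2S,3R,4R,5S,8S,9R,10R)-2,3-(isopropylidenedioxy)-7-(TBS-oxy)-19-(TBDPS-oxy)-12,13,14,15,16-pentanorlabd-6-en-11-al
Conditions: Me2AlCl (1.5 equiv), CH2Cl2 (0.01 M), −78 → −30 °C; Et3N, then aq. NaHCO3
Reagents that add atoms: none
Why: Me2AlCl binds the formyl oxygen of 22 and lowers the LUMO of the (E)-enal, which then adds to the s-cis 2-silyloxydiene in a concerted, asynchronous, suprafacial [4+2] cycloaddition; the closest known reaction type is the Lewis-acid-promoted intramolecular Diels–Alder reaction of terminally activated 1,7,9-decatrienes. Ring B closes as the cyclohexene of the cycloaddition (new bonds C5–C10 and C8–C9, alkene moved to C6=C7), and ring A closes as the six-membered ring spanned by the tether C1–C4, which folds as a chair. C9 and C10 are linked by the (E)-geometry of the enal, so C11 ends cis to C20; the trans relation of C5 and C10 follows from the endo transition state (formyl group under the diene, tether anti), which aluminium complexation reinforces; C8 follows from the (Z)-enol ether, whose methyl group points outward and ends cis to C11. The absolute sense at all four new centres comes from C2–C4: in the favoured chair O2 and C18 are equatorial, whereas attack on the other diene face would put O2 and C18 in 1,3-diaxial contact with C20. The regiochemistry is imposed by the tether and not by the polarisation of the diene (the silyloxy carbon ends 1,3 to the formyl-bearing carbon), so the bond from C5 to the enal β-carbon C10 should lead, and high dilution is used to suppress intermolecular Mukaiyama–Michael addition. The step needs endo over exo selectivity and survival of the silyl enol ether, which the proton-scavenging Me2AlCl and the low temperature should secure.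

**Step 16**
Reactants: 24 (S)-4-methyldihydrofuran-2(3H)-one
Product: 25 methyl (S)-4-bromo-3-methylbutanoate
Conditions: HBr (g), MeOH, 0 °C → rt
Reagents that add atoms: hydrogen bromide, Br; methanol, CO
Why: Acid-mediated ring opening of a γ-lactone by bromide at the O-bearing carbon (SN2, alkyl–oxygen cleavage) with Fischer esterification; the stereocentre is one carbon away from the reacting site and is not touched.

**Step 17**
Reactants: 25 methyl (S)-4-bromo-3-methylbutanoate
Product: 26 [(S)-4-methoxy-2-methyl-4-oxobutyl]triphenylphosphonium bromide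
Conditions: PPh3 (1.2 equiv), MeCN, reflux
Reagents that add atoms: triphenylphosphine, c1ccc(cc1)P(c1ccccc1)c1ccccc1
Why: SN2 quaternisation of triphenylphosphine by a primary, β-branched bromide; prolonged heating is expected to be needed.

**Step 18**
Reactants: 23 (2S,3R,4R,5S,8S,9R,10R)-2,3-(isopropylidenedioxy)-7-(TBS-oxy)-19-(TBDPS-oxy)-12,13,14,15,16-pentanorlabd-6-en-11-al; 26 [(S)-4-methoxy-2-methyl-4-oxobutyl]triphenylphosphonium bromide
Product: 28 methyl (2S,3R,4R,5S,8S,9R,10S,11Z,13S)-2,3-(isopropylidenedioxy)-7-(TBS-oxy)-19-(TBDPS-oxy)labda-6,11-dien-15-oate, via ylide 27 (not isolated)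
Conditions: 26 (1.6 equiv), NaN(SiMe3)2 (1.5 equiv), THF, −78 → 0 °C; then 23, −78 °C → rt
Reagents that add atoms: none
Why: Wittig olefination with a non-stabilised ylide (deprotonation next to phosphorus is far easier than next to the ester) forms C11=C12, mainly (Z). The formyl group of 23 is already equatorial, so C9 should be kept, and the silyl enol ether protects the C7 carbonyl from the ylide.

**Step 19**
Reactants: 28 methyl (2S,3R,4R,5S,8S,9R,10S,11Z,13S)-2,3-(isopropylidenedioxy)-7-(TBS-oxy)-19-(TBDPS-oxy)labda-6,11-dien-15-oate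
Product: 29 methyl (2S,3R,4R,5S,8S,9R,10S,13R)-2,3-(isopropylidenedioxy)-7-(TBS-oxy)-19-(TBDPS-oxy)labd-6-en-15-oate
Conditions: H2 (1 atm), Pd/C (10 wt %), EtOAc, rt
Reagents that add atoms: none
Why: Heterogeneous hydrogenation of the disubstituted alkene; the hindered trisubstituted silyl enol ether reacts much more slowly, and C13 is not involved (its descriptor changes only through the priority rules).

**Step 20**
Reactants: 29 methyl (2S,3R,4R,5S,8S,9R,10S,13R)-2,3-(isopropylidenedioxy)-7-(TBS-oxy)-19-(TBDPS-oxy)labd-6-en-15-oate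
Product: 30 methyl (2S,3R,4R,5S,8S,9R,10S,13R)-2,3-(isopropylidenedioxy)-7-oxo-19-(TBDPS-oxy)labdan-15-oate
Conditions: Bu4NF (1.2 equiv), AcOH (1.5 equiv), THF, 0 °C
Reagents that add atoms: none
Why: Buffered fluoride cleaves the silyl enol ether within minutes and protonates C6, well before the neopentyl TBDPS ether reacts. Any epimerisation at C8 is harmless because that centre is removed in the next step.

**Step 21**
Reactants: 30 methyl (2S,3R,4R,5S,8S,9R,10S,13R)-2,3-(isopropylidenedioxy)-7-oxo-19-(TBDPS-oxy)labdan-15-oate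
Product: 31 methyl (2S,3R,4R,5S,9S,10R,13R)-2,3-(isopropylidenedioxy)-19-(TBDPS-oxy)-7-(trifluoromethanesulfonyloxy)labd-7-en-15-oate
Conditions: Tf2O (1.5 equiv), 2,6-di-tert-butyl-4-methylpyridine (2.5 equiv), CH2Cl2, 0 °C → rt
Reagents that add atoms: trifluoromethanesulfonic anhydride, O=S(=O)(OS(=O)(=O)C(F)(F)F)C(F)(F)F
Why: Thermodynamic enol triflate formation: O-triflation of the ketone and loss of a proton to the hindered base favour the more substituted C7=C8 enol triflate. This erases C8; the changed descriptors at C9 and C10 come from the priority rules only.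

**Step 22**
Reactants: 31 methyl (2S,3R,4R,5S,9S,10R,13R)-2,3-(isopropylidenedioxy)-19-(TBDPS-oxy)-7-(trifluoromethanesulfonyloxy)labd-7-en-15-oate
Product: 32 methyl (2S,3R,4R,5S,9R,10S,13R)-2,3-(isopropylidenedioxy)-19-(TBDPS-oxy)labd-7-en-15-oate
Conditions: Pd(OAc)2 (5 mol %), PPh3 (10 mol %), HCO2H (3 equiv), Bu3N (4 equiv), DMF, 60 °C
Reagents that add atoms: none
Why: Palladium-catalysed formate reduction of an enol triflate: oxidative addition to zerovalent palladium, formate-to-hydride exchange with loss of CO2, and reductive elimination replace the triflate by hydrogen without moving the alkene.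

**Step 23**
Reactants: 32 methyl (2S,3R,4R,5S,9R,10S,13R)-2,3-(isopropylidenedioxy)-19-(TBDPS-oxy)labd-7-en-15-oate
Product: 33 (2S,3R,4R,5S,9R,10S,13R)-2,3-(isopropylidenedioxy)-19-(TBDPS-oxy)labd-7-en-15-oic acid
Conditions: LiOH·H2O (5 equiv), THF–MeOH–H2O (3:1:1), rt; 1 M HCl to pH 4
Reagents that add atoms: lithium hydroxide, [Li+].[OH-]
Why: Saponification of the unhindered methyl ester, done here because later intermediates carry an aldehyde and then an acetate that would not survive hydroxide; ketal, silyl ether and alkene are stable.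

**Step 24**
Reactants: 33 (2S,3R,4R,5S,9R,10S,13R)-2,3-(isopropylidenedioxy)-19-(TBDPS-oxy)labd-7-en-15-oic acid
Product: 34 (2S,3R,4R,5S,9R,10S,13R)-19-hydroxy-2,3-(isopropylidenedioxy)labd-7-en-15-oic acid
Conditions: Bu4NF (4 equiv), THF, 45 °C; aq. NH4Cl
Reagents that add atoms: none
Why: Fluoride cleavage of the neopentyl silyl ether (Si–F bond formation); warming is expected to be needed at this hindered position, and one extra equivalent of fluoride is consumed by the acid.

**Step 25**
Reactants: 34 (2S,3R,4R,5S,9R,10S,13R)-19-hydroxy-2,3-(isopropylidenedioxy)labd-7-en-15-oic acid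
Product: 35 (2S,3R,4S,5S,9R,10S,13R)-2,3-(isopropylidenedioxy)-19-oxolabd-7-en-15-oic acid
Conditions: Dess–Martin periodinane (1.5 equiv), NaHCO3, CH2Cl2, 0 °C → rt
Reagents that add atoms: none
Why: Dess–Martin oxidation of the only free alcohol; the new aldehyde has no α-hydrogen, and with O3 still in the ketal no retro-aldol is possible.

**Step 26**
Reactants: 35 (2S,3R,4S,5S,9R,10S,13R)-2,3-(isopropylidenedioxy)-19-oxolabd-7-en-15-oic acid
Product: 36 (2S,3R,4S,5S,9R,10S,13R)-2,3-dihydroxy-19-oxolabd-7-en-15-oic acid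
Conditions: AcOH–H2O (4:1), 45 °C
Reagents that add atoms: none
Why: Acid-catalysed hydrolysis of the acetonide; aqueous acetic acid is too weak to protonate the trisubstituted alkene, so the 7-ene should stay in place.

**Step 27**
Reactants: 36 (2S,3R,4S,5S,9R,10S,13R)-2,3-dihydroxy-19-oxolabd-7-en-15-oic acid
Product: 38 (2S,3R,4S,5S,9R,10S,13R)-2-acetoxy-3-hydroxy-19-oxolabd-7-en-15-oic acid, via mixed anhydride 37 (not isolated)
Conditions: Ac2O (3 equiv), pyridine, 0 °C; then H2O–THF, rt
Reagents that add atoms: acetic anhydride, CC(=O)OC(C)=O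
Why: Rate-selective acetylation: the equatorial C2 hydroxyl is acylated, while the axial C3 hydroxyl, flanked by the quaternary C4, should stay free without an acyl-transfer catalyst. The acid forms a mixed anhydride that the aqueous work-up hydrolyses.

## Compound list

1 | (S)-2-[(PMB-oxy)methyl]oxirane | COc1ccc(COC[C@@H]2CO2)cc1 | starting material
2 | (S)-1-(PMB-oxy)pent-4-yn-2-ol | O[C@@H](CC#C)COCc1ccc(OC)cc1 | intermediate
3 | (S)-2-(TBS-oxy)-1-(PMB-oxy)pent-4-yne | CC(C)(C)[Si](C)(C)O[C@@H](CC#C)COCc1ccc(OC)cc1 | intermediate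
4 | dimethyl[(1E,4S)-2-methyl-5-(PMB-oxy)-4-(TBS-oxy)pent-1-enyl]alane | CC(C)(C)[Si](C)(C)O[C@@H](C/C(C)=C/[Al](C)C)COCc1ccc(OC)cc1 | intermediate (not isolated)
5 | methyl (2E,5S)-3-methyl-6-(PMB-oxy)-5-(TBS-oxy)hex-2-enoate | CC(C)(C)[Si](C)(C)O[C@@H](C/C(C)=C/C(=O)OC)COCc1ccc(OC)cc1 | intermediate
6 | methyl (2E,5S)-6-hydroxy-3-methyl-5-(TBS-oxy)hex-2-enoate | CC(C)(C)[Si](C)(C)O[C@@H](C/C(C)=C/C(=O)OC)CO | intermediate
7 | 2-methyl-2-vinyloxirane (racemic) | CC1(CO1)C=C | starting material
8 | methyl (2E,5S)-3-methyl-6-oxo-5-(TBS-oxy)hex-2-enoate | CC(C)(C)[Si](C)(C)O[C@@H](C/C(C)=C/C(=O)OC)C=O | intermediate (not isolated)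
9 | methyl (2E,5S,6R,7S)-6-hydroxy-7-(hydroxymethyl)-3,7-dimethyl-5-(TBS-oxy)nona-2,8-dienoate | CC(C)(C)[Si](C)(C)O[C@@H](C/C(C)=C/C(=O)OC)[C@H](O)[C@@](C)(C=C)CO | intermediate
10 | methyl (2E,5S,6R,7S)-3,7-dimethyl-5-(TBS-oxy)-6-(TES-oxy)-7-[(TES-oxy)methyl]nona-2,8-dienoate | CC(C)(C)[Si](C)(C)O[C@@H](C/C(C)=C/C(=O)OC)[C@H](O[Si](CC)(CC)CC)[C@@](C)(C=C)CO[Si](CC)(CC)CC | intermediate
11 | methyl (2E,5S,6R,7R)-8,9-dihydroxy-3,7-dimethyl-5-(TBS-oxy)-6-(TES-oxy)-7-[(TES-oxy)methyl]non-2-enoate (both C8 epimers) | CC(C)(C)[Si](C)(C)O[C@@H](C/C(C)=C/C(=O)OC)[C@H](O[Si](CC)(CC)CC)[C@@](C)(C(O)CO)CO[Si](CC)(CC)CC | intermediate (not isolated)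
12 | methyl (2E,5S,6R,7S)-7-formyl-3,7-dimethyl-5-(TBS-oxy)-6,8-bis(TES-oxy)oct-2-enoate | CC(C)(C)[Si](C)(C)O[C@@H](C/C(C)=C/C(=O)OC)[C@H](O[Si](CC)(CC)CC)[C@@](C)(C=O)CO[Si](CC)(CC)CC | intermediate (not isolated)
13 | methyl (2E,5S,6R,7S)-7-(hydroxymethyl)-3,7-dimethyl-5-(TBS-oxy)-6,8-bis(TES-oxy)oct-2-enoate | CC(C)(C)[Si](C)(C)O[C@@H](C/C(C)=C/C(=O)OC)[C@H](O[Si](CC)(CC)CC)[C@@](C)(CO)CO[Si](CC)(CC)CC | intermediate
14 | methyl (2E,5S,6R,7R)-3,7-dimethyl-5-(TBS-oxy)-7-[(TBDPS-oxy)methyl]-6,8-bis(TES-oxy)oct-2-enoate | CC(C)(C)[Si](C)(C)O[C@@H](C/C(C)=C/C(=O)OC)[C@H](O[Si](CC)(CC)CC)[C@@](C)(CO[Si](c1ccccc1)(c1ccccc1)C(C)(C)C)CO[Si](CC)(CC)CC | intermediate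
15 | methyl (2E,5S,6R,7R)-3,7-dimethyl-8-oxo-5-(TBS-oxy)-7-[(TBDPS-oxy)methyl]-6-(TES-oxy)oct-2-enoate | CC(C)(C)[Si](C)(C)O[C@@H](C/C(C)=C/C(=O)OC)[C@H](O[Si](CC)(CC)CC)[C@@](C)(CO[Si](c1ccccc1)(c1ccccc1)C(C)(C)C)C=O | intermediate
16 | dimethyl (2-oxobutyl)phosphonate | CCC(=O)CP(=O)(OC)OC | starting material
17 | methyl (2E,5S,6R,7R,8E)-3,7-dimethyl-10-oxo-5-(TBS-oxy)-7-[(TBDPS-oxy)methyl]-6-(TES-oxy)dodeca-2,8-dienoate | CC(C)(C)[Si](C)(C)O[C@@H](C/C(C)=C/C(=O)OC)[C@H](O[Si](CC)(CC)CC)[C@@](C)(CO[Si](c1ccccc1)(c1ccccc1)C(C)(C)C)/C=C/C(=O)CC | intermediate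
18 | methyl (2E,5S,6R,7R,8E)-5,6-dihydroxy-3,7-dimethyl-10-oxo-7-[(TBDPS-oxy)methyl]dodeca-2,8-dienoate | O[C@@H](C/C(C)=C/C(=O)OC)[C@H](O)[C@@](C)(CO[Si](c1ccccc1)(c1ccccc1)C(C)(C)C)/C=C/C(=O)CC | intermediate (not isolated)
19 | methyl (2E,5S,6R,7R,8E)-5,6-(isopropylidenedioxy)-3,7-dimethyl-10-oxo-7-[(TBDPS-oxy)methyl]dodeca-2,8-dienoate | CC1(C)O[C@@H](C/C(C)=C/C(=O)OC)[C@H](O1)[C@@](C)(CO[Si](c2ccccc2)(c2ccccc2)C(C)(C)C)/C=C/C(=O)CC | intermediate
20 | methyl (2E,5S,6R,7R,8E,10Z)-5,6-(isopropylidenedioxy)-3,7-dimethyl-10-(TBS-oxy)-7-[(TBDPS-oxy)methyl]dodeca-2,8,10-trienoate | CC1(C)O[C@@H](C/C(C)=C/C(=O)OC)[C@H](O1)[C@@](C)(CO[Si](c2ccccc2)(c2ccccc2)C(C)(C)C)/C=C/C(O[Si](C)(C)C(C)(C)C)=C/C | intermediate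
21 | (2E,5S,6R,7R,8E,10Z)-5,6-(isopropylidenedioxy)-3,7-dimethyl-10-(TBS-oxy)-7-[(TBDPS-oxy)methyl]dodeca-2,8,10-trien-1-ol | CC1(C)O[C@@H](C/C(C)=C/CO)[C@H](O1)[C@@](C)(CO[Si](c2ccccc2)(c2ccccc2)C(C)(C)C)/C=C/C(O[Si](C)(C)C(C)(C)C)=C/C | intermediate
22 | (2E,5S,6R,7R,8E,10Z)-5,6-(isopropylidenedioxy)-3,7-dimethyl-10-(TBS-oxy)-7-[(TBDPS-oxy)methyl]dodeca-2,8,10-trienal | CC1(C)O[C@@H](C/C(C)=C/C=O)[C@H](O1)[C@@](C)(CO[Si](c2ccccc2)(c2ccccc2)C(C)(C)C)/C=C/C(O[Si](C)(C)C(C)(C)C)=C/C | intermediate
23 | (2S,3R,4R,5S,8S,9R,10R)-2,3-(isopropylidenedioxy)-7-(TBS-oxy)-19-(TBDPS-oxy)-12,13,14,15,16-pentanorlabd-6-en-11-al | CC1(C)O[C@H]2C[C@@]3(C)[C@H](C=O)[C@H](C)C(O[Si](C)(C)C(C)(C)C)=C[C@@H]3[C@](C)(CO[Si](c4ccccc4)(c4ccccc4)C(C)(C)C)[C@H]2O1 | intermediate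
24 | (S)-4-methyldihydrofuran-2(3H)-one | O=C1C[C@H](C)CO1 | starting material
25 | methyl (S)-4-bromo-3-methylbutanoate | COC(=O)C[C@H](C)CBr | intermediate
26 | [(S)-4-methoxy-2-methyl-4-oxobutyl]triphenylphosphonium bromide | COC(=O)C[C@H](C)C[P+](c1ccccc1)(c1ccccc1)c1ccccc1.[Br-] | intermediate
27 | methyl (S)-3-methyl-4-(triphenylphosphoranylidene)butanoate | COC(=O)C[C@H](C)C=P(c1ccccc1)(c1ccccc1)c1ccccc1 | intermediate (not isolated)
28 | methyl (2S,3R,4R,5S,8S,9R,10S,11Z,13S)-2,3-(isopropylidenedioxy)-7-(TBS-oxy)-19-(TBDPS-oxy)labda-6,11-dien-15-oate | CC1(C)O[C@H]2C[C@@]3(C)[C@H](/C=C\[C@@H](C)CC(=O)OC)[C@H](C)C(O[Si](C)(C)C(C)(C)C)=C[C@@H]3[C@](C)(CO[Si](c4ccccc4)(c4ccccc4)C(C)(C)C)[C@H]2O1 | intermediate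
29 | methyl (2S,3R,4R,5S,8S,9R,10S,13R)-2,3-(isopropylidenedioxy)-7-(TBS-oxy)-19-(TBDPS-oxy)labd-6-en-15-oate | CC1(C)O[C@H]2C[C@@]3(C)[C@H](CC[C@@H](C)CC(=O)OC)[C@H](C)C(O[Si](C)(C)C(C)(C)C)=C[C@@H]3[C@](C)(CO[Si](c4ccccc4)(c4ccccc4)C(C)(C)C)[C@H]2O1 | intermediate
30 | methyl (2S,3R,4R,5S,8S,9R,10S,13R)-2,3-(isopropylidenedioxy)-7-oxo-19-(TBDPS-oxy)labdan-15-oate | CC1(C)O[C@H]2C[C@@]3(C)[C@H](CC[C@@H](C)CC(=O)OC)[C@H](C)C(=O)C[C@@H]3[C@](C)(CO[Si](c4ccccc4)(c4ccccc4)C(C)(C)C)[C@H]2O1 | intermediate
31 | methyl (2S,3R,4R,5S,9S,10R,13R)-2,3-(isopropylidenedioxy)-19-(TBDPS-oxy)-7-(trifluoromethanesulfonyloxy)labd-7-en-15-oate | CC1(C)O[C@H]2C[C@@]3(C)[C@H](CC[C@@H](C)CC(=O)OC)C(C)=C(OS(=O)(=O)C(F)(F)F)C[C@@H]3[C@](C)(CO[Si](c4ccccc4)(c4ccccc4)C(C)(C)C)[C@H]2O1 | intermediate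
32 | methyl (2S,3R,4R,5S,9R,10S,13R)-2,3-(isopropylidenedioxy)-19-(TBDPS-oxy)labd-7-en-15-oate | CC1(C)O[C@H]2C[C@@]3(C)[C@H](CC[C@@H](C)CC(=O)OC)C(C)=CC[C@@H]3[C@](C)(CO[Si](c4ccccc4)(c4ccccc4)C(C)(C)C)[C@H]2O1 | intermediate
33 | (2S,3R,4R,5S,9R,10S,13R)-2,3-(isopropylidenedioxy)-19-(TBDPS-oxy)labd-7-en-15-oic acid | CC1(C)O[C@H]2C[C@@]3(C)[C@H](CC[C@@H](C)CC(=O)O)C(C)=CC[C@@H]3[C@](C)(CO[Si](c4ccccc4)(c4ccccc4)C(C)(C)C)[C@H]2O1 | intermediate
34 | (2S,3R,4R,5S,9R,10S,13R)-19-hydroxy-2,3-(isopropylidenedioxy)labd-7-en-15-oic acid | CC1(C)O[C@H]2C[C@@]3(C)[C@H](CC[C@@H](C)CC(=O)O)C(C)=CC[C@@H]3[C@](C)(CO)[C@H]2O1 | intermediate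
35 | (2S,3R,4S,5S,9R,10S,13R)-2,3-(isopropylidenedioxy)-19-oxolabd-7-en-15-oic acid | CC1(C)O[C@H]2C[C@@]3(C)[C@H](CC[C@@H](C)CC(=O)O)C(C)=CC[C@@H]3[C@](C)(C=O)[C@H]2O1 | intermediate
36 | (2S,3R,4S,5S,9R,10S,13R)-2,3-dihydroxy-19-oxolabd-7-en-15-oic acid | O[C@H]1C[C@@]2(C)[C@H](CC[C@@H](C)CC(=O)O)C(C)=CC[C@@H]2[C@](C)(C=O)[C@H]1O | intermediate
37 | acetic (2S,3R,4S,5S,9R,10S,13R)-2-acetoxy-3-hydroxy-19-oxolabd-7-en-15-oic anhydride | CC(=O)O[C@H]1C[C@@]2(C)[C@H](CC[C@@H](C)CC(=O)OC(C)=O)C(C)=CC[C@@H]2[C@](C)(C=O)[C@H]1O | intermediate (not isolated)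
38 | (2S,3R,4S,5S,9R,10S,13R)-2-acetoxy-3-hydroxy-19-oxolabd-7-en-15-oic acid | CC(=O)O[C@H]1C[C@@]2(C)[C@H](CC[C@@H](C)CC(=O)O)C(C)=CC[C@@H]2[C@](C)(C=O)[C@H]1O | target

## Step count and least certain steps

Total step count: 27. Longest linear sequence: 25 (steps 1–15 and 18–27); steps 16 and 17 make the side-chain reagent.

**Step 15 (key step).** Endo/exo control may erode, because the C20 methyl group sits under the diene in the endo transition state, and the tether-imposed regiochemistry runs against the polarisation of the silyloxy diene, so the cycloaddition may be slow enough for protodesilylation of the enol ether or intermolecular Michael-type oligomerisation to compete. Fallback: set out from 20 and run the cycloaddition thermally on the ester, without Lewis acid (toluene, 2,6-di-tert-butyl-4-methylphenol, base-washed sealed vessel, 170 °C), to the C11 methyl ester analogue of 23 F1. Reduce this with i-Bu2AlH to the C11 primary alcohol analogue of 23 F2, and oxidise with Dess–Martin periodinane to come back to the route at 23. The thermal reaction gives up some endo preference in exchange for a robust substrate.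

**Step 5.** The transient α-silyloxy aldehyde may epimerise at C2 under the phosphate base, the TBS group of 6 may migrate from O2 to O3 and take the alcohol out of the catalytic cycle, and catalyst control may be weakened by the bias of the C2 centre. Fallback: set out from 6 and oxidise it with Dess–Martin periodinane to 8, now isolated. Separately, open 7 with bis(pinacolato)diboron under palladium catalysis to (E)-2-methyl-4-(pinacolboryl)but-2-en-1-ol F3 and silylate it to its triethylsilyl ether F4. Allylboration of 8 with F4 through a closed chair transition state (Felkin–Anh face, hydroxymethyl arm anti to the new hydroxyl) should give the O-mono(triethylsilyl) analogue of 9 F5, and TESOTf then silylates O3 to come back at 10. This replaces catalyst control by reagent geometry and substrate control.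

**Step 21.** Enolisation may leak towards C6 and give the less substituted enol triflate, which would lead to the 6-ene. Fallback: set out from 30 and equilibrate it to the more substituted trimethylsilyl enol ether under thermodynamic silylation conditions (Me3SiCl, NaI, Et3N, MeCN, 40 °C), giving the 7-(trimethylsilyloxy)-7-ene F6, which can be purified from its regioisomer. Fluoride-triggered triflation of F6 (CsF, PhNTf2, 1,2-dimethoxyethane) is regiospecific and comes back at 31. The regiochemistry is then fixed at an isolable stage.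

**Step 27.** Acetylation may spill over to O3, or the acetyl group may migrate between O2 and O3 under the basic conditions, and the mixed anhydride may complicate control of stoichiometry. Fallback: set out from 36 and use a borinic-acid-catalysed monoacylation of the cis-diol (2-aminoethyl diphenylborinate 10 mol %, AcCl, i-Pr2NEt, MeCN, 0 °C). The cyclic borinate activates the equatorial oxygen of a cis-1,2-diol, so the site is chosen by the catalyst and not by relative rates. The route comes back at 38 after aqueous work-up, and the fallback makes no new isolated compound (F0).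

## Further compounds

F1 | step 15 | methyl (2S,3R,4R,5S,8S,9R,10R)-2,3-(isopropylidenedioxy)-7-(TBS-oxy)-19-(TBDPS-oxy)-12,13,14,15,16-pentanorlabd-6-en-11-oate | CC1(C)O[C@H]2C[C@@]3(C)[C@H](C(=O)OC)[C@H](C)C(O[Si](C)(C)C(C)(C)C)=C[C@@H]3[C@](C)(CO[Si](c4ccccc4)(c4ccccc4)C(C)(C)C)[C@H]2O1
F2 | step 15 | (2S,3R,4R,5S,8S,9R,10R)-2,3-(isopropylidenedioxy)-7-(TBS-oxy)-19-(TBDPS-oxy)-12,13,14,15,16-pentanorlabd-6-en-11-ol | CC1(C)O[C@H]2C[C@@]3(C)[C@H](CO)[C@H](C)C(O[Si](C)(C)C(C)(C)C)=C[C@@H]3[C@](C)(CO[Si](c4ccccc4)(c4ccccc4)C(C)(C)C)[C@H]2O1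
F3 | step 5 | (E)-2-methyl-4-(4,4,5,5-tetramethyl-1,3,2-dioxaborolan-2-yl)but-2-en-1-ol | OC/C(C)=C/CB1OC(C)(C)C(C)(C)O1
F4 | step 5 | (E)-triethyl{[2-methyl-4-(4,4,5,5-tetramethyl-1,3,2-dioxaborolan-2-yl)but-2-en-1-yl]oxy}silane | CC[Si](CC)(CC)OC/C(C)=C/CB1OC(C)(C)C(C)(C)O1
F5 | step 5 | methyl (2E,5S,6R,7S)-6-hydroxy-3,7-dimethyl-5-(TBS-oxy)-7-[(TES-oxy)methyl]nona-2,8-dienoate | CC(C)(C)[Si](C)(C)O[C@@H](C/C(C)=C/C(=O)OC)[C@H](O)[C@@](C)(C=C)CO[Si](CC)(CC)CC
F6 | step 21 | methyl (2S,3R,4R,5S,9S,10R,13R)-2,3-(isopropylidenedioxy)-19-(TBDPS-oxy)-7-(trimethylsilyloxy)labd-7-en-15-oate | CC1(C)O[C@H]2C[C@@]3(C)[C@H](CC[C@@H](C)CC(=O)OC)C(C)=C(O[Si](C)(C)C)C[C@@H]3[C@](C)(CO[Si](c4ccccc4)(c4ccccc4)C(C)(C)C)[C@H]2O1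
F0 | step 27 | none | none
A1 | alternative 1 | allyl (2S,3R,4S,5S,9R,10S,13R)-2,3-dihydroxy-19-oxolabd-7-en-15-oate | O[C@H]1C[C@@]2(C)[C@H](CC[C@@H](C)CC(=O)OCC=C)C(C)=CC[C@@H]2[C@](C)(C=O)[C@H]1O
A2 | alternative 1 | 2,3-seco trialdehyde allyl ester (C2 aldehyde on the C10 arm and two formyl groups on C4) | O=CC[C@@]1(C)[C@H](CC[C@@H](C)CC(=O)OCC=C)C(C)=CC[C@@H]1C(C)(C=O)C=O
A3 | alternative 2 | allyl 2-oxo-3-(TBS-oxy)-19-(PMB-oxy)labd-7-en-15-oate | O=C1C[C@@]2(C)[C@H](CC[C@@H](C)CC(=O)OCC=C)C(C)=CC[C@@H]2[C@](C)(COCc2ccc(OC)cc2)[C@H]1O[Si](C)(C)C(C)(C)C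
A4 | alternative 2 | acyclic allenene trimethylsilyl enol ether (C1=C2 enol ether, (E)-C5=C10 alkene, C6=C7=C8 allene) | C=C(O[Si](C)(C)C)[C@H](O[Si](C)(C)C(C)(C)C)[C@@](C)(COCc1ccc(OC)cc1)/C=C(\C)[C@H](CC[C@@H](C)CC(=O)OCC=C)C(C)=C=C
A5 | alternative 3 | methyl 2,3-(isopropylidenedioxy)-19-(TBS-oxy)-13,14,15,16-tetranorlabd-7-en-12-oate | CC1(C)O[C@H]2C[C@@]3(C)[C@H](CC(=O)OC)C(C)=CC[C@@H]3[C@](C)(CO[Si](C)(C)C(C)(C)C)[C@H]2O1
A6 | alternative 3 | ring A cyclohexene (C1=C10) bearing the methyl (2E,4Z)-4-methylhexa-2,4-dienoate arm on C5 | CC1(C)O[C@H]2C=C(C)[C@H](C/C=C(C)\C=C\C(=O)OC)[C@](C)(CO[Si](C)(C)C(C)(C)C)[C@H]2O1
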